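**Plan** (labdane numbering: C1–C10 decalin, C11–C16 side chain, C17 on C8, C18/C19 on C4, C20 on C10)

- Retrosynthesis, late cuts: C8=C17 (ketone methylenation), then C12–C13 (B-alkyl Suzuki coupling of a C9 vinyl group with an (E)-enol triflate). This leaves a trans-decalin with oxygen on C8 and the ester carbon C11 on C9.
- Key cut: C5–C10 and C8–C9 together, by an intramolecular Diels–Alder reaction. It is possible because ring B holds C5, C10 and C9 as contiguous stereocentres, C8 can be an oxygen-bearing diene terminus, C11 is a carbonyl on C9, and C1–C4 of ring A can act as the tether.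
- The triene is cut at C6=C7 (cross-metathesis), C9–C11 and C10–C20 (alkyne carboalumination–acylation), C4–C18 (enolate methylation) and C3–C4 (aldol).
- Forward: aldol, quaternary C4, dienophile, enal, silyloxydiene, rings A and B closed in one step, then hydrogenation, C11 to vinyl, side chain, C8 methylene, acetate diacid.
- Stereochemistry: C3 from a reagent-controlled boron aldol; C4 from chelate-controlled methylation anti to O3; C5, C9, C10 (and the transient C8) from alkene geometry and the ester-endo, chair-tether transition state steered by C3/C4; 13E from stereoretentive coupling.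

Key step: step 7

Remark: the (R,R)-configured boron controller of step 1 is assumed to deliver the (3S)-aldol; should it give (3R), its (S,S)-enantiomer is used with nothing else changed.

Step 1
Reactants: 1 tert-butyl pent-4-enoate; 2 pent-4-ynal
Product: 4 tert-butyl (2S,3S)-3-hydroxy-2-(prop-2-en-1-yl)hept-6-ynoate, via boron enolate 3 (not isolated)
Conditions: (R,R)-N,N'-bis{[3,5-bis(trifluoromethyl)phenyl]sulfonyl}-1,2-diphenylethane-1,2-diamine, BBr3, CH2Cl2, rt, then evaporation; 1, Et3N, PhMe–hexane, −78 °C; then 2, −78 °C; pH 7 buffer, MeOH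
Reagents that add atoms: none
Why: Enantioselective boron-mediated ester aldol addition through a closed Zimmerman–Traxler transition state, in which the C2-symmetric diazaborolidine on boron differentiates the aldehyde faces and sets C3 as (S), while the anti C2 centre from the E(O)-enolate is of no consequence because it is planarised in step 2.

Step 2
Reactants: 4 tert-butyl (2S,3S)-3-hydroxy-2-(prop-2-en-1-yl)hept-6-ynoate
Product: 6 tert-butyl (2R,3S)-3-hydroxy-2-methyl-2-(prop-2-en-1-yl)hept-6-ynoate, via trilithio species 5 (not isolated)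
Conditions: LiN(iPr)2 (3.3 equiv), THF, −78 → −20 °C; then MeI (1.1 equiv), −78 → −40 °C; aq. NH4Cl
Reagents that add atoms: iodomethane CI
Why: Fráter–Seebach alkylation, in which the lithium alkoxide–enolate chelate is methylated on the face away from the C3 side chain, so that the methyl group (C18) enters anti to O3 and the quaternary C4 is set with the ester in the future axial C19 position; the lithium acetylide is not alkylated at this temperature.

Step 3
Reactants: 6 tert-butyl (2R,3S)-3-hydroxy-2-methyl-2-(prop-2-en-1-yl)hept-6-ynoate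
Product: 7 tert-butyl (2R,3S)-3-[(tert-butyldimethylsilyl)oxy]-2-methyl-2-(prop-2-en-1-yl)hept-6-ynoate
Conditions: TBSOTf, 2,6-lutidine, CH2Cl2, 0 °C
Reagents that add atoms: tert-butyldimethylsilyl triflate CC(C)(C)[Si](C)(C)OS(=O)(=O)C(F)(F)F
Why: Silyl ether formation with the silyl triflate, which is reactive enough for a secondary alcohol next to a quaternary carbon; the alcohol must be masked before an enal is present in the molecule.

Step 4
Reactants: 7 tert-butyl (2R,3S)-3-[(tert-butyldimethylsilyl)oxy]-2-methyl-2-(prop-2-en-1-yl)hept-6-ynoate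
Product: 9 1-tert-butyl 8-methyl (2R,3S,6E)-3-[(tert-butyldimethylsilyl)oxy]-2,6-dimethyl-2-(prop-2-en-1-yl)oct-6-enedioate, via alkenylalane 8 (not isolated)
Conditions: Me3Al (3 equiv), Cp2ZrCl2 (0.25 equiv), CH2Cl2, 0 °C → rt; then ClCO2Me, 0 °C → rt
Reagents that add atoms: trimethylaluminium C[Al](C)C; methyl chloroformate COC(=O)Cl
Why: Negishi zirconium-catalysed carboalumination adds methyl (C20) and aluminium syn across the terminal alkyne with methyl on the internal carbon, and acylation of the alkenyl–aluminium bond with retention gives only the (E)-3-methyl-enoate, installed after the last strong-base step so that it is never exposed to amide bases.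

Step 5
Reactants: 9 1-tert-butyl 8-methyl (2R,3S,6E)-3-[(tert-butyldimethylsilyl)oxy]-2,6-dimethyl-2-(prop-2-en-1-yl)oct-6-enedioate
Product: 10 1-tert-butyl 8-methyl (2R,3S,6E)-3-[(tert-butyldimethylsilyl)oxy]-2,6-dimethyl-2-[(2E)-4-oxobut-2-en-1-yl]oct-6-enedioate
Conditions: crotonaldehyde (5 equiv), RuCl2(H2IMes)(=CH-C6H4-2-OiPr) (second-generation Hoveyda–Grubbs catalyst, 5 mol %), CH2Cl2, 40 °C
Reagents that add atoms: (E)-crotonaldehyde C/C=C/C=O
Why: Olefin cross-metathesis of the unhindered terminal alkene with an enal partner, the trisubstituted electron-poor enoate being inert to the catalyst, which delivers C7 and C8 as the (E)-enal.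

Step 6
Reactants: 10 1-tert-butyl 8-methyl (2R,3S,6E)-3-[(tert-butyldimethylsilyl)oxy]-2,6-dimethyl-2-[(2E)-4-oxobut-2-en-1-yl]oct-6-enedioate
Product: 11 1-tert-butyl 8-methyl (2R,3S,6E)-3-[(tert-butyldimethylsilyl)oxy]-2-[(1E,3E)-4-[(tert-butyldimethylsilyl)oxy]buta-1,3-dien-1-yl]-2,6-dimethyloct-6-enedioate
Conditions: TBSOTf, Et3N, Et2O, −78 → 0 °C
Reagents that add atoms: tert-butyldimethylsilyl triflate CC(C)(C)[Si](C)(C)OS(=O)(=O)C(F)(F)F
Why: Silyl dienol ether formation by O-silylation of the enal and removal of a C5 proton (soft enolisation), the s-trans enal giving the (E)-enol ether and the bulky quaternary C4 the (E)-C5=C6 bond, while the far less acidic esters are left alone.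

Step 7
Reactants: 11 1-tert-butyl 8-methyl (2R,3S,6E)-3-[(tert-butyldimethylsilyl)oxy]-2-[(1E,3E)-4-[(tert-butyldimethylsilyl)oxy]buta-1,3-dien-1-yl]-2,6-dimethyloct-6-enedioate
Product: 12 1-tert-butyl 5-methyl 2,6-bis[(tert-butyldimethylsilyl)oxy]-1,4a-dimethyl-1,2,3,4,4a,5,6,8a-octahydronaphthalene-1,5-dicarboxylate (labdane numbering: trans-fused, Δ6, 3β-OTBS, 8β-OTBS, 9β-CO2Me, 4β-CO2tBu, 4α-CH3, 10β-CH3, 5α-H)
Conditions: PhMe (0.005 M, degassed), BHT (cat.), base-washed sealed tube, 170 °C
Reagents that add atoms: none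
Why: A thermal, concerted but asynchronous normal-demand [4+2] cycloaddition in which the HOMO of the (1E,3E)-1-silyloxydiene (largest coefficient at C5) meets the LUMO of the (E)-β-methyl enoate (largest coefficient at C10), so that C5–C10 bonding leads and C8–C9 follows; the closest known reaction type is the intramolecular Diels–Alder reaction of ester-activated (E)-1,7,9-decatrienes to trans-decalins with an angular methyl group. Ring B closes as the new cyclohexene by the two-bond cycloaddition itself, and ring A closes as the six-membered carbocycle spanned by the C1–C4 tether, which sits in a chair in the transition state and is helped into the reactive rotamer by the quaternary C4 next to the diene. C9 and C10 follow from suprafacial addition to the (E)-enoate (C11 ester cis to C20), C8 and C5 from suprafacial addition to the (E,E)-diene (C8–O cis to C4), and the relation between the two pairs from the ester-endo, tether-exo arrangement, which gives the trans ring fusion with the ester cis to the C8 silyloxy group. The step needs endo over exo selectivity and one diene face: the first should be secured by the advanced C5–C10 bonding of this polarised diene/dienophile pair together with the endo preference of the conjugated ester, the second by the tether chair that keeps the C3 silyloxy group equatorial and puts the flat ester, not the C18 methyl, in the axial position syn to the C20 methyl. No Lewis acid is used, so that the silyl dienol ether and the tert-butyl ester survive.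

Step 8
Reactants: 12 Δ6 cycloadduct (3β,8β-bis-OTBS, 9β-CO2Me, 4β-CO2tBu)
Product: 13 1-tert-butyl 5-methyl 2,6-bis[(tert-butyldimethylsilyl)oxy]-1,4a-dimethyldecahydronaphthalene-1,5-dicarboxylate (labdane numbering: 3β,8β-bis-OTBS, 9β-CO2Me, 4β-CO2tBu, 5α-H, 10β-CH3)
Conditions: H2 (1 atm), Pd/C (10 %), EtOAc, rt
Reagents that add atoms: none
Why: Heterogeneous catalytic hydrogenation of the only C=C bond, which creates no stereocentre and is done before any other alkene is introduced.

Step 9
Reactants: 13 saturated diester (9β-CO2Me, 4β-CO2tBu)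
Product: 14 tert-butyl 2,6-bis[(tert-butyldimethylsilyl)oxy]-5-(hydroxymethyl)-1,4a-dimethyldecahydronaphthalene-1-carboxylate (labdane numbering: 9β-CH2OH = C11 alcohol)
Conditions: iBu2AlH (2.5 equiv), CH2Cl2, −78 → −20 °C; Rochelle salt
Reagents that add atoms: none
Why: Hydride reduction of an ester, selective because the methyl ester sits on the secondary C9 whereas the tert-butyl ester on quaternary C4 is shielded by its own bulk, the C3 silyl ether and the axial environment.

Step 10
Reactants: 14 C11 alcohol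
Product: 15 tert-butyl 2,6-bis[(tert-butyldimethylsilyl)oxy]-5-formyl-1,4a-dimethyldecahydronaphthalene-1-carboxylate (labdane numbering: 9β-CHO = C11 aldehyde)
Conditions: Dess–Martin periodinane, NaHCO3, CH2Cl2, 0 °C → rt
Reagents that add atoms: none
Why: Dess–Martin oxidation under buffered, non-basic conditions, which should neither eliminate the β-silyloxy group nor disturb C9, whose equatorial formyl group is in any case the stable epimer.

Step 11
Reactants: 15 C11 aldehyde
Product: 16 tert-butyl 2,6-bis[(tert-butyldimethylsilyl)oxy]-5-ethenyl-1,4a-dimethyldecahydronaphthalene-1-carboxylate (labdane numbering: 9β-vinyl, C11=C12)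
Conditions: Ph3PCH3Br, KOtBu, THF, 0 °C; then 15, 0 °C → rt
Reagents that add atoms: methyltriphenylphosphonium bromide C[P+](c1ccccc1)(c1ccccc1)c1ccccc1.[Br-]
Why: Wittig methylenation with the small unstabilised ylide, which adds to the hindered aldehyde faster than it can deprotonate C9, and brings in C12.

Step 12
Reactants: 17 tert-butyl acetoacetate
Product: 18 tert-butyl (2E)-3-{[(trifluoromethyl)sulfonyl]oxy}but-2-enoate
Conditions: Tf2O, aq. Me4NOH, hexanes, 5 °C
Reagents that add atoms: triflic anhydride O=S(=O)(OS(=O)(=O)C(F)(F)F)C(F)(F)F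
Why: Two-phase (Schotten–Baumann type) enol triflation, in which the non-chelated tetramethylammonium enolate reacts in its extended form and gives the (E)-enol triflate, with the leaving group trans to the ester.

Step 13
Reactants: 16 9β-vinyl decalin; 18 tert-butyl (2E)-3-{[(trifluoromethyl)sulfonyl]oxy}but-2-enoate
Product: 20 di-tert-butyl (13E)-3β,8β-bis[(tert-butyldimethylsilyl)oxy]-17-norlabd-13-ene-15,19-dioate, via alkylborane 19 (not isolated)
Conditions: 9-BBN-H dimer, THF, rt → 40 °C; then 18, PdCl2(dppf) (5 mol %), AsPh3, K3PO4 (3 M aq.), DMF, rt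
Reagents that add atoms: none
Why: B-alkyl Suzuki–Miyaura coupling, in which anti-Markovnikov hydroboration puts boron on C12 and the palladium-catalysed coupling replaces the triflate with retention of alkene geometry, so the C12–C13 bond forms with the 13E enoate fixed.

Step 14
Reactants: 20 di-tert-butyl (13E)-3β,8β-bis[(tert-butyldimethylsilyl)oxy]-17-norlabd-13-ene-15,19-dioate
Product: 21 di-tert-butyl (13E)-3β,8β-dihydroxy-17-norlabd-13-ene-15,19-dioate
Conditions: HF·pyridine, pyridine, THF, 0 °C → 40 °C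
Reagents that add atoms: none
Why: Fluoride-mediated cleavage of both silyl ethers under mildly acidic conditions, chosen over basic fluoride so that a C8 alkoxide cannot add in conjugate fashion to the side-chain enoate, while the tert-butyl esters are untouched.

Step 15
Reactants: 21 di-tert-butyl (13E)-3β,8β-dihydroxy-17-norlabd-13-ene-15,19-dioate
Product: 22 di-tert-butyl (13E)-3β-acetoxy-8β-hydroxy-17-norlabd-13-ene-15,19-dioate
Conditions: Ac2O (1.2 equiv), pyridine, 0 °C → rt
Reagents that add atoms: acetic anhydride CC(=O)OC(C)=O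
Why: Sterically controlled acylation, in which the equatorial 3β-hydroxyl reacts while the axial 8β-hydroxyl, syn-axial to the C20 methyl and flanked by the C9 side chain, should react far more slowly.

Step 16
Reactants: 22 di-tert-butyl (13E)-3β-acetoxy-8β-hydroxy-17-norlabd-13-ene-15,19-dioate
Product: 23 di-tert-butyl (13E)-3β-acetoxy-8-oxo-17-norlabd-13-ene-15,19-dioate
Conditions: Dess–Martin periodinane, NaHCO3, CH2Cl2, rt
Reagents that add atoms: none
Why: Dess–Martin oxidation of the remaining hindered secondary alcohol to the C8 ketone under neutral conditions that leave the acetate, the esters and C9 alone.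

Step 17
Reactants: 23 di-tert-butyl (13E)-3β-acetoxy-8-oxo-17-norlabd-13-ene-15,19-dioate
Product: 24 di-tert-butyl 3β-acetoxylabda-8(17),13E-diene-15,19-dioate
Conditions: Zn, CH2Br2, TiCl4, THF, 0 °C (reagent pre-formed); then 23, CH2Cl2, rt; aq. NaHCO3
Reagents that add atoms: dibromomethane BrCBr
Why: Takai–Lombardo methylenation, whose non-basic geminal dizinc/titanium reagent converts hindered, enolisable ketones into methylene compounds without attacking esters or the acetate and without epimerising C9, bringing in C17.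

Step 18
Reactants: 24 di-tert-butyl 3β-acetoxylabda-8(17),13E-diene-15,19-dioate
Product: 26 3β-acetoxy-agathic acid, via bis(trimethylsilyl) ester 25 (not isolated)
Conditions: TMSOTf, 2,6-lutidine, CH2Cl2, 0 °C → rt; then H2O (pH 4 buffer)
Reagents that add atoms: none
Why: Silyl-triflate-mediated tert-butyl ester cleavage (O-silylation, then loss of isobutene), which is indifferent to the steric shielding of the C19 carbonyl and is buffered by lutidine so that neither the exocyclic alkene nor the acetate is touched, the silyl esters being hydrolysed on work-up.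

**Compound list**

1 | tert-butyl pent-4-enoate | C=CCCC(=O)OC(C)(C)C | starting material
2 | pent-4-ynal | C#CCCC=O | starting material
3 | E(O)-boron enolate of 1 on the (R,R)-diazaborolidine | C=CC/C=C(\OC(C)(C)C)OB1N(S(=O)(=O)c2cc(cc(c2)C(F)(F)F)C(F)(F)F)[C@H](c2ccccc2)[C@@H](c2ccccc2)N1S(=O)(=O)c1cc(cc(c1)C(F)(F)F)C(F)(F)F | intermediate
4 | tert-butyl (2S,3S)-3-hydroxy-2-(prop-2-en-1-yl)hept-6-ynoate | C#CCC[C@H](O)[C@H](CC=C)C(=O)OC(C)(C)C | intermediate
5 | trilithio species of 4 (acetylide, alkoxide, chelated ester enolate) | [Li]C#CCC[C@H](O[Li])/C(CC=C)=C(\O[Li])OC(C)(C)C | intermediate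
6 | tert-butyl (2R,3S)-3-hydroxy-2-methyl-2-(prop-2-en-1-yl)hept-6-ynoate | C#CCC[C@H](O)[C@](C)(C(=O)OC(C)(C)C)CC=C | intermediate
7 | tert-butyl (2R,3S)-3-[(tert-butyldimethylsilyl)oxy]-2-methyl-2-(prop-2-en-1-yl)hept-6-ynoate | C#CCC[C@H](O[Si](C)(C)C(C)(C)C)[C@](C)(C(=O)OC(C)(C)C)CC=C | intermediate
8 | (E)-alkenyl(dimethyl)alane from 7 (Al on C9, cis to the new methyl) | C[Al](C)/C=C(\C)CC[C@H](O[Si](C)(C)C(C)(C)C)[C@](C)(C(=O)OC(C)(C)C)CC=C | intermediate
9 | 1-tert-butyl 8-methyl (2R,3S,6E)-3-[(tert-butyldimethylsilyl)oxy]-2,6-dimethyl-2-(prop-2-en-1-yl)oct-6-enedioate | COC(=O)/C=C(\C)CC[C@H](O[Si](C)(C)C(C)(C)C)[C@](C)(C(=O)OC(C)(C)C)CC=C | intermediate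
10 | 1-tert-butyl 8-methyl (2R,3S,6E)-3-[(tert-butyldimethylsilyl)oxy]-2,6-dimethyl-2-[(2E)-4-oxobut-2-en-1-yl]oct-6-enedioate | COC(=O)/C=C(\C)CC[C@H](O[Si](C)(C)C(C)(C)C)[C@](C)(C(=O)OC(C)(C)C)C/C=C/C=O | intermediate
11 | 1-tert-butyl 8-methyl (2R,3S,6E)-3-[(tert-butyldimethylsilyl)oxy]-2-[(1E,3E)-4-[(tert-butyldimethylsilyl)oxy]buta-1,3-dien-1-yl]-2,6-dimethyloct-6-enedioate (cycloaddition precursor) | COC(=O)/C=C(\C)CC[C@H](O[Si](C)(C)C(C)(C)C)[C@](C)(C(=O)OC(C)(C)C)/C=C/C=C/O[Si](C)(C)C(C)(C)C | intermediate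
12 | trans-fused Δ6 cycloadduct: 1-tert-butyl 5-methyl 2,6-bis[(tert-butyldimethylsilyl)oxy]-1,4a-dimethyl-1,2,3,4,4a,5,6,8a-octahydronaphthalene-1,5-dicarboxylate (3β,8β-bis-OTBS, 9β-CO2Me, 4β-CO2tBu, 4α-CH3, 10β-CH3, 5α-H) | CC(C)(C)[Si](C)(C)O[C@H]1C=C[C@@H]2[C@](C)(CC[C@H](O[Si](C)(C)C(C)(C)C)[C@]2(C)C(=O)OC(C)(C)C)[C@H]1C(=O)OC | intermediate
13 | saturated decalin diester (as 12 without the C6=C7 bond) | CC(C)(C)[Si](C)(C)O[C@H]1CC[C@@H]2[C@](C)(CC[C@H](O[Si](C)(C)C(C)(C)C)[C@]2(C)C(=O)OC(C)(C)C)[C@H]1C(=O)OC | intermediate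
14 | C11 alcohol (9β-hydroxymethyl, 3β,8β-bis-OTBS, 4β-CO2tBu) | CC(C)(C)[Si](C)(C)O[C@H]1CC[C@@H]2[C@](C)(CC[C@H](O[Si](C)(C)C(C)(C)C)[C@]2(C)C(=O)OC(C)(C)C)[C@H]1CO | intermediate
15 | C11 aldehyde (9β-formyl, 3β,8β-bis-OTBS, 4β-CO2tBu) | CC(C)(C)[Si](C)(C)O[C@H]1CC[C@@H]2[C@](C)(CC[C@H](O[Si](C)(C)C(C)(C)C)[C@]2(C)C(=O)OC(C)(C)C)[C@H]1C=O | intermediate
16 | 9β-vinyl decalin (C11=C12, 3β,8β-bis-OTBS, 4β-CO2tBu) | CC(C)(C)[Si](C)(C)O[C@H]1CC[C@@H]2[C@](C)(CC[C@H](O[Si](C)(C)C(C)(C)C)[C@]2(C)C(=O)OC(C)(C)C)[C@H]1C=C | intermediate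
17 | tert-butyl acetoacetate | CC(=O)CC(=O)OC(C)(C)C | starting material
18 | tert-butyl (2E)-3-{[(trifluoromethyl)sulfonyl]oxy}but-2-enoate | C/C(OS(=O)(=O)C(F)(F)F)=C\C(=O)OC(C)(C)C | intermediate
19 | B-alkyl-9-borabicyclo[3.3.1]nonane from 16 (boron on C12) | CC(C)(C)[Si](C)(C)O[C@H]1CC[C@@H]2[C@](C)(CC[C@H](O[Si](C)(C)C(C)(C)C)[C@]2(C)C(=O)OC(C)(C)C)[C@H]1CCB3C4CCCC3CCC4 | intermediate
20 | di-tert-butyl (13E)-3β,8β-bis[(tert-butyldimethylsilyl)oxy]-17-norlabd-13-ene-15,19-dioate | CC(C)(C)[Si](C)(C)O[C@H]1CC[C@@H]2[C@](C)(CC[C@H](O[Si](C)(C)C(C)(C)C)[C@]2(C)C(=O)OC(C)(C)C)[C@H]1CC/C(C)=C/C(=O)OC(C)(C)C | intermediate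
21 | di-tert-butyl (13E)-3β,8β-dihydroxy-17-norlabd-13-ene-15,19-dioate | O[C@H]1CC[C@@H]2[C@](C)(CC[C@H](O)[C@]2(C)C(=O)OC(C)(C)C)[C@H]1CC/C(C)=C/C(=O)OC(C)(C)C | intermediate
22 | di-tert-butyl (13E)-3β-acetoxy-8β-hydroxy-17-norlabd-13-ene-15,19-dioate | O[C@H]1CC[C@@H]2[C@](C)(CC[C@H](OC(C)=O)[C@]2(C)C(=O)OC(C)(C)C)[C@H]1CC/C(C)=C/C(=O)OC(C)(C)C | intermediate
23 | di-tert-butyl (13E)-3β-acetoxy-8-oxo-17-norlabd-13-ene-15,19-dioate | O=C1CC[C@@H]2[C@](C)(CC[C@H](OC(C)=O)[C@]2(C)C(=O)OC(C)(C)C)[C@H]1CC/C(C)=C/C(=O)OC(C)(C)C | intermediate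
24 | di-tert-butyl 3β-acetoxylabda-8(17),13E-diene-15,19-dioate | C=C1CC[C@@H]2[C@](C)(CC[C@H](OC(C)=O)[C@]2(C)C(=O)OC(C)(C)C)[C@H]1CC/C(C)=C/C(=O)OC(C)(C)C | intermediate
25 | bis(trimethylsilyl) 3β-acetoxylabda-8(17),13E-diene-15,19-dioate | C=C1CC[C@@H]2[C@](C)(CC[C@H](OC(C)=O)[C@]2(C)C(=O)O[Si](C)(C)C)[C@H]1CC/C(C)=C/C(=O)O[Si](C)(C)C | intermediate
26 | 3β-acetoxy-agathic acid (3β-acetoxylabda-8(17),13E-diene-15,19-dioic acid) | C=C1CC[C@@H]2[C@](C)(CC[C@H](OC(C)=O)[C@]2(C)C(=O)O)[C@H]1CC/C(C)=C/C(=O)O | target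

**Step count**

Total: 18 steps. Longest linear sequence: 17 steps (steps 1–11 and 13–18); step 12 is a one-step side branch.

**Steps most likely to fail**

Step 7. The cycloaddition may leak into the tether-endo (cis-fused) pathway or onto the other diene face, or be so slow at 170 °C that the silyl dienol ether is lost by adventitious protonation. Fallback: setting out from triene 11, the methyl enoate is reduced with iBu2AlH (CH2Cl2, −78 °C) to the allylic alcohol tert-butyl (2R,3S,6E)-3-[(tert-butyldimethylsilyl)oxy]-2-[(1E,3E)-4-[(tert-butyldimethylsilyl)oxy]buta-1,3-dien-1-yl]-8-hydroxy-2,6-dimethyloct-6-enoate F1. This is oxidised with MnO2 (CH2Cl2, rt) to the enal tert-butyl (2R,3S,6E)-3-[(tert-butyldimethylsilyl)oxy]-2-[(1E,3E)-4-[(tert-butyldimethylsilyl)oxy]buta-1,3-dien-1-yl]-2,6-dimethyl-8-oxooct-6-enoate F2. With the aldehyde as the more strongly activating and more endo-directing group, the same two bonds should form at or below 80 °C in toluene, giving the Δ6 9β-formyl cycloadduct F3. Hydrogenation of F3 (H2, Pd/C, EtOAc) returns to the route at aldehyde 15, and steps 9 and 10 are then not needed.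

Step 4. The Lewis-acidic aluminium and zirconium species may attack the tert-butyl ester during the long carbometalation, or the alkenylalane may be acylated incompletely. Fallback: setting out from alkyne 7, gold-catalysed Markovnikov hydration (Ph3PAuNTf2 cat., MeOH–H2O, rt) gives the methyl ketone tert-butyl (2R,3S)-3-[(tert-butyldimethylsilyl)oxy]-2-methyl-6-oxo-2-(prop-2-en-1-yl)heptanoate F4. Horner–Wadsworth–Emmons olefination with trimethyl phosphonoacetate (NaH, THF, 0 °C → rt) then returns to the route at enoate 9. This path is not stereospecific, and the minor (Z)-isomer would have to be removed by chromatography.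

Step 15. The acylation may not discriminate well enough between the two secondary hydroxyls, either through over-acetylation at C8 or through sluggish reaction at the neopentyl-type C3. Fallback: setting out from diol 21, both alcohols are oxidised (Dess–Martin periodinane) to the diketone di-tert-butyl (13E)-3,8-dioxo-17-norlabd-13-ene-15,19-dioate F5. Wittig methylenation with a small excess of Ph3P=CH2 (THF, 0 °C → rt) should take place at the C8 carbonyl only, since the C3 carbonyl is flanked by the quaternary C4, giving di-tert-butyl 3-oxolabda-8(17),13E-diene-15,19-dioate F6. NaBH4 (MeOH, 0 °C) delivers hydride to the α-face of C3, away from the axial C19 ester and the C20 methyl, to give di-tert-butyl 3β-hydroxylabda-8(17),13E-diene-15,19-dioate F7. Acetylation (Ac2O, pyridine, DMAP) returns to the route at compound 24.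

**Further compounds**

F1 | step 7 | tert-butyl (2R,3S,6E)-3-[(tert-butyldimethylsilyl)oxy]-2-[(1E,3E)-4-[(tert-butyldimethylsilyl)oxy]buta-1,3-dien-1-yl]-8-hydroxy-2,6-dimethyloct-6-enoate | OC/C=C(\C)CC[C@H](O[Si](C)(C)C(C)(C)C)[C@](C)(C(=O)OC(C)(C)C)/C=C/C=C/O[Si](C)(C)C(C)(C)C
F2 | step 7 | tert-butyl (2R,3S,6E)-3-[(tert-butyldimethylsilyl)oxy]-2-[(1E,3E)-4-[(tert-butyldimethylsilyl)oxy]buta-1,3-dien-1-yl]-2,6-dimethyl-8-oxooct-6-enoate | O=C/C=C(\C)CC[C@H](O[Si](C)(C)C(C)(C)C)[C@](C)(C(=O)OC(C)(C)C)/C=C/C=C/O[Si](C)(C)C(C)(C)C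
F3 | step 7 | trans-fused Δ6 cycloadduct aldehyde (3β,8β-bis-OTBS, 9β-CHO, 4β-CO2tBu, 4α-CH3, 10β-CH3, 5α-H) | CC(C)(C)[Si](C)(C)O[C@H]1C=C[C@@H]2[C@](C)(CC[C@H](O[Si](C)(C)C(C)(C)C)[C@]2(C)C(=O)OC(C)(C)C)[C@H]1C=O
F4 | step 4 | tert-butyl (2R,3S)-3-[(tert-butyldimethylsilyl)oxy]-2-methyl-6-oxo-2-(prop-2-en-1-yl)heptanoate | CC(=O)CC[C@H](O[Si](C)(C)C(C)(C)C)[C@](C)(C(=O)OC(C)(C)C)CC=C
F5 | step 15 | di-tert-butyl (13E)-3,8-dioxo-17-norlabd-13-ene-15,19-dioate | O=C1CC[C@@H]2[C@](C)(CCC(=O)[C@]2(C)C(=O)OC(C)(C)C)[C@H]1CC/C(C)=C/C(=O)OC(C)(C)C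
F6 | step 15 | di-tert-butyl 3-oxolabda-8(17),13E-diene-15,19-dioate | C=C1CC[C@@H]2[C@](C)(CCC(=O)[C@]2(C)C(=O)OC(C)(C)C)[C@H]1CC/C(C)=C/C(=O)OC(C)(C)C
F7 | step 15 | di-tert-butyl 3β-hydroxylabda-8(17),13E-diene-15,19-dioate | C=C1CC[C@@H]2[C@](C)(CC[C@H](O)[C@]2(C)C(=O)OC(C)(C)C)[C@H]1CC/C(C)=C/C(=O)OC(C)(C)C
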